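**Strategy.** Ring C of unit 2 (units counted from the free-C8 end) is not taken from epicatechin but closed onto a ring A aryne, C4a≡C8a, that already carries unit 1 at C8. In one operation the benzylic hydroxyl of a syn-aldol aldehyde adds to C8a and the C4a anion so formed adds to the formyl carbon C4, making O1–C8a and C4–C4a and giving the upper dimer as a C4 carbinol. The feature exploited is the meta-oxygenation of ring A: the C5 oxygen polarises the aryne so that oxygen goes to C8a and carbon to C4a. Precursors are an ortho-silylaryl triflate and an Evans glycolate aldol product; 2+2 Friedel–Crafts coupling and hydrogenolysis finish.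

Key step: step 12

Remark: flavan numbering (O1, C2, C3, C4, C4a, C5–C8, C8a; ring A = benzo ring, ring B = catechol ring, ring C = pyran ring) is used for every unit, and the units are counted 1 to 4 from the end with the free C8 to the end with the C4 methylene. The target is named throughout as the all-(4β→8) epicatechin tetramer. Compounds 6, 12, 13 and 15 are assumed to be commercial.

Step 1
Reactants: 1 (−)-epicatechin
Product: 2 5,7,3',4'-tetra-O-benzyl-(−)-epicatechin
Conditions: BnBr, K2CO3, DMF, 0 °C to rt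
Reagents that add atoms: benzyl bromide, BrCc1ccccc1
Why: Williamson etherification of the four phenols under carbonate, which is too weak to deprotonate the secondary 3-OH, so that C2 and C3 are untouched.

Step 2
Reactants: 2 5,7,3',4'-tetra-O-benzyl-(−)-epicatechin
Product: 3 3,5,7,3',4'-penta-O-benzyl-(−)-epicatechin
Conditions: NaH, BnBr, n-Bu4NI (cat.), DMF, 0 °C to rt
Reagents that add atoms: benzyl bromide, BrCc1ccccc1
Why: Williamson etherification of the 3-alkoxide, safe for C2 because with all phenols capped no quinone methide can form.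

Step 3
Reactants: 3 3,5,7,3',4'-penta-O-benzyl-(−)-epicatechin
Product: 4 4β-(2-ethoxyethoxy)-3,5,7,3',4'-penta-O-benzylepicatechin
Conditions: DDQ, 2-ethoxyethanol, CH2Cl2, rt
Reagents that add atoms: 2-ethoxyethanol, CCOCCO
Why: DDQ benzylic oxidation removes hydride from C4 to give the ring A stabilised flavan-4-yl cation, which the alcohol should trap trans to the 3-benzyloxy group (4β).

Step 4
Reactants: 4 4β-(2-ethoxyethoxy)-3,5,7,3',4'-penta-O-benzylepicatechin; 3 3,5,7,3',4'-penta-O-benzyl-(−)-epicatechin (4 equiv)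
Product: 5 deca-O-benzyl epicatechin-(4β→8)-epicatechin (lower dimer; units 3 and 4)
Conditions: TMSOTf (cat.), CH2Cl2, −78 °C
Reagents that add atoms: none
Why: Lewis acid Friedel–Crafts alkylation by the C4 cation at C8 of the nucleophile, with the new C4 centre set 4β by attack anti to the 3-benzyloxy group and oligomers suppressed by excess 3.

Step 5
Reactants: 6 3,5-bis(benzyloxy)phenol
Product: 7 2-bromo-3,5-bis(benzyloxy)phenol
Conditions: NBS (1.0 equiv), i-Pr2NH (cat.), CH2Cl2, −78 to 0 °C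
Reagents that add atoms: N-bromosuccinimide, O=C1CCC(=O)N1Br
Why: amine-mediated electrophilic bromination of a phenol, in which the hydrogen-bonded N-bromoamine delivers bromine ortho to the hydroxyl.

Step 6
Reactants: 4 4β-(2-ethoxyethoxy)-3,5,7,3',4'-penta-O-benzylepicatechin; 7 2-bromo-3,5-bis(benzyloxy)phenol (3 equiv)
Product: 8 2-bromo-3,5-bis(benzyloxy)-6-(penta-O-benzylepicatechin-4β-yl)phenol
Conditions: TMSOTf (cat.), CH2Cl2, −78 °C
Reagents that add atoms: none
Why: Friedel–Crafts alkylation by the C4 cation of unit 1 at the free carbon ortho to the hydroxyl, which is less hindered than the carbon between two benzyloxy groups (the same preference as C8 over C6 in flavan nucleophiles), with 4β from attack anti to the 3-benzyloxy group.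

Step 7
Reactants: 8 2-bromo-3,5-bis(benzyloxy)-6-(penta-O-benzylepicatechin-4β-yl)phenol
Product: 11 3,5-bis(benzyloxy)-2-(penta-O-benzylepicatechin-4β-yl)-6-(trimethylsilyl)phenyl triflate, via trimethylsilyl ether 9 (not isolated), via lithium silylphenoxide 10 (not isolated)
Conditions: HMDS, THF, 65 °C, then evaporate; n-BuLi, THF, −78 °C; Tf2O, −78 to 0 °C
Reagents that add atoms: hexamethyldisilazane, C[Si](C)(C)N[Si](C)(C)C; triflic anhydride, O=S(=O)(OS(=O)(=O)C(F)(F)F)C(F)(F)F
Why: O-silylation, bromine–lithium exchange and retro-Brook 1,3-shift of silicon from oxygen to the future C4a, then triflation of the freed phenoxide, is the standard route to ortho-silylaryl triflates.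

Step 8
Reactants: 12 (S)-4-benzyloxazolidin-2-one; 13 benzyloxyacetyl chloride
Product: 14 (S)-4-benzyl-3-[(benzyloxy)acetyl]oxazolidin-2-one
Conditions: n-BuLi, THF, −78 °C; then 13, −78 to 0 °C
Reagents that add atoms: none
Why: N-acylation of the lithiated oxazolidinone by the acid chloride.

Step 9
Reactants: 14 (S)-4-benzyl-3-[(benzyloxy)acetyl]oxazolidin-2-one; 15 3,4-bis(benzyloxy)benzaldehyde
Product: 18 (S)-4-benzyl-3-[(2S,3R)-2-(benzyloxy)-3-[3,4-bis(benzyloxy)phenyl]-3-hydroxypropanoyl]oxazolidin-2-one, via boron enolate 16 (not isolated), via boron aldolate 17 (not isolated)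
Conditions: n-Bu2BOTf, i-Pr2NEt, CH2Cl2, −78 to 0 °C; 15, −78 to 0 °C; then pH 7 buffer, MeOH, H2O2, 0 °C
Reagents that add atoms: none
Why: Evans syn glycolate aldol, in which the Z boron enolate reacts through a chair Zimmerman–Traxler transition state on the face away from the auxiliary benzyl group and so sets both new centres (2S,3R), the future C3 and C2 of unit 2.

Step 10
Reactants: 18 (S)-4-benzyl-3-[(2S,3R)-2-(benzyloxy)-3-[3,4-bis(benzyloxy)phenyl]-3-hydroxypropanoyl]oxazolidin-2-one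
Product: 19 (1R,2R)-2-(benzyloxy)-1-[3,4-bis(benzyloxy)phenyl]propane-1,3-diol
Conditions: LiBH4, MeOH (1 equiv), THF, 0 °C
Reagents that add atoms: none
Why: reductive cleavage of the exocyclic imide carbonyl by LiBH4 releases the auxiliary and the primary alcohol without touching either stereocentre.

Step 11
Reactants: 19 (1R,2R)-2-(benzyloxy)-1-[3,4-bis(benzyloxy)phenyl]propane-1,3-diol
Product: 20 (2S,3R)-2-(benzyloxy)-3-[3,4-bis(benzyloxy)phenyl]-3-hydroxypropanal
Conditions: TEMPO (cat.), PhI(OAc)2, CH2Cl2, 0 °C to rt; used crude at once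
Reagents that add atoms: none
Why: oxoammonium (TEMPO) oxidation takes the primary alcohol much faster than the hindered secondary one, and the base-free medium should spare the epimerisable C2 of the aldehyde.

Step 12
Reactants: 11 3,5-bis(benzyloxy)-2-(penta-O-benzylepicatechin-4β-yl)-6-(trimethylsilyl)phenyl triflate; 20 (2S,3R)-2-(benzyloxy)-3-[3,4-bis(benzyloxy)phenyl]-3-hydroxypropanal (2 equiv)
Product: 22 penta-O-benzylepicatechin-(4β→8)-3,5,7,3',4'-penta-O-benzyl-4-hydroxyepicatechin (upper dimer; C4 carbinol as epimer mixture), via aryne 21 (not isolated)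
Conditions: KF, 18-crown-6, THF, 0 °C to rt, slow addition of 11
Reagents that add atoms: none
Why: Proposed new method: fluoride takes the trimethylsilyl group from C4a and expels triflate from C8a to give aryne 21; the fluoride-bonded benzylic hydroxyl of 20 (on the future C2) adds to C8a and the aryl anion left at C4a adds to the C4 aldehyde before it is protonated. The closest known reaction type is the aryne annulation of salicylaldehydes and salicylates (O-arylation, then capture of the aryl anion by the neighbouring carbonyl), here transferred to an aliphatic aldol. Ring C of unit 2 closes by 6-exo-trig attack of C4a on the formyl carbon after the intermolecular O1–C8a bond. C2 and C3 come unchanged from 20, while the new C4 carbinol centre is not controlled and need not be, because step 13 ionises it. The required regioselectivity (oxygen at C8a, carbon at C4a) rests on the inductive polarisation of the aryne by the 5-benzyloxy group, which places the negative charge at C4a, and it must override the bulk of the unit 1 substituent at C8. Excess 20 in THF, a poor proton donor, should favour ring closure over simple O-arylation, and the mild fluoride source should limit retro-aldol loss and epimerisation of 20.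

Step 13
Reactants: 22 penta-O-benzylepicatechin-(4β→8)-3,5,7,3',4'-penta-O-benzyl-4-hydroxyepicatechin (upper dimer); 5 deca-O-benzyl epicatechin-(4β→8)-epicatechin (3 equiv)
Product: 23 eicosa-O-benzyl epicatechin-(4β→8) tetramer
Conditions: TMSOTf (0.3 equiv), 4 Å MS, CH2Cl2, −78 to −30 °C
Reagents that add atoms: none
Why: Lewis acid ionisation of the C4 carbinol of unit 2 with loss of water (taken up by the sieves) and Friedel–Crafts attack by C8 of unit 3, with the 4β configuration set by attack anti to the 3-benzyloxy group on the 2,3-cis ring and excess 5 suppressing self-condensation.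

Step 14
Reactants: 23 eicosa-O-benzyl epicatechin-(4β→8) tetramer
Product: 24 epicatechin-(4β→8)-epicatechin-(4β→8)-epicatechin-(4β→8)-epicatechin (the target)
Conditions: H2 (1 atm), Pd(OH)2/C, THF/MeOH/H2O, rt
Reagents that add atoms: none
Why: hydrogenolysis of the twenty benzyl ethers under neutral conditions leaves the acid-labile interflavan bonds and all stereocentres intact.

**Compound list**

1 | (−)-epicatechin, (2R,3R) | Oc1cc(O)c2c(c1)O[C@H](c1ccc(O)c(O)c1)[C@H](O)C2 | starting material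
2 | 5,7,3',4'-tetra-O-benzyl-(−)-epicatechin (2R,3R; 3-OH free) | c1(OCc2ccccc2)cc(OCc2ccccc2)c2c(c1)O[C@H](c1ccc(OCc3ccccc3)c(OCc3ccccc3)c1)[C@H](O)C2 | intermediate
3 | 3,5,7,3',4'-penta-O-benzyl-(−)-epicatechin (2R,3R) | c1(OCc2ccccc2)cc(OCc2ccccc2)c2c(c1)O[C@H](c1ccc(OCc3ccccc3)c(OCc3ccccc3)c1)[C@H](OCc1ccccc1)C2 | intermediate
4 | 4β-(2-ethoxyethoxy)-3,5,7,3',4'-penta-O-benzylepicatechin (2,3-cis, 3,4-trans) | c1(OCc2ccccc2)cc(OCc2ccccc2)c2c(c1)O[C@H](c1ccc(OCc3ccccc3)c(OCc3ccccc3)c1)[C@H](OCc1ccccc1)[C@H]2OCCOCC | intermediate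
5 | deca-O-benzyl epicatechin-(4β→8)-epicatechin, penta-O-benzylepicatechin-(4β→8)-penta-O-benzylepicatechin (lower dimer) | c1(OCc2ccccc2)cc(OCc2ccccc2)c2c(c1)O[C@H](c1ccc(OCc3ccccc3)c(OCc3ccccc3)c1)[C@H](OCc1ccccc1)[C@H]2c1c(OCc3ccccc3)cc(OCc3ccccc3)c2c1O[C@H](c1ccc(OCc3ccccc3)c(OCc3ccccc3)c1)[C@H](OCc1ccccc1)C2 | intermediate
6 | 3,5-bis(benzyloxy)phenol | Oc1cc(OCc2ccccc2)cc(OCc2ccccc2)c1 | starting material
7 | 2-bromo-3,5-bis(benzyloxy)phenol | Oc1cc(OCc2ccccc2)cc(OCc2ccccc2)c1Br | intermediate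
8 | 2-bromo-3,5-bis(benzyloxy)-6-(penta-O-benzylepicatechin-4β-yl)phenol (aryl group trans to the 3-benzyloxy group) | c1(OCc2ccccc2)cc(OCc2ccccc2)c2c(c1)O[C@H](c1ccc(OCc3ccccc3)c(OCc3ccccc3)c1)[C@H](OCc1ccccc1)[C@H]2c1c(OCc3ccccc3)cc(OCc3ccccc3)c(Br)c1O | intermediate
9 | trimethylsilyl ether of 8 | c1(OCc2ccccc2)cc(OCc2ccccc2)c2c(c1)O[C@H](c1ccc(OCc3ccccc3)c(OCc3ccccc3)c1)[C@H](OCc1ccccc1)[C@H]2c1c(OCc3ccccc3)cc(OCc3ccccc3)c(Br)c1O[Si](C)(C)C | intermediate (not isolated)
10 | lithium 3,5-bis(benzyloxy)-2-(penta-O-benzylepicatechin-4β-yl)-6-(trimethylsilyl)phenoxide | c1(OCc2ccccc2)cc(OCc2ccccc2)c2c(c1)O[C@H](c1ccc(OCc3ccccc3)c(OCc3ccccc3)c1)[C@H](OCc1ccccc1)[C@H]2c1c(OCc3ccccc3)cc(OCc3ccccc3)c([Si](C)(C)C)c1[O-].[Li+] | intermediate (not isolated)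
11 | 3,5-bis(benzyloxy)-2-(penta-O-benzylepicatechin-4β-yl)-6-(trimethylsilyl)phenyl trifluoromethanesulfonate | c1(OCc2ccccc2)cc(OCc2ccccc2)c2c(c1)O[C@H](c1ccc(OCc3ccccc3)c(OCc3ccccc3)c1)[C@H](OCc1ccccc1)[C@H]2c1c(OCc3ccccc3)cc(OCc3ccccc3)c([Si](C)(C)C)c1OS(=O)(=O)C(F)(F)F | intermediate
12 | (S)-4-benzyloxazolidin-2-one | O=C1N[C@@H](Cc2ccccc2)CO1 | starting material
13 | benzyloxyacetyl chloride | O=C(Cl)COCc1ccccc1 | starting material
14 | (S)-4-benzyl-3-[(benzyloxy)acetyl]oxazolidin-2-one | O=C(COCc1ccccc1)N1[C@@H](Cc2ccccc2)COC1=O | intermediate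
15 | 3,4-bis(benzyloxy)benzaldehyde | O=Cc1ccc(OCc2ccccc2)c(OCc2ccccc2)c1 | starting material
16 | (Z)-di-n-butylboron enolate of 14 | CCCCB(CCCC)O/C(=C\OCc1ccccc1)N1[C@@H](Cc2ccccc2)COC1=O | intermediate (not isolated)
17 | di-n-butylboron aldolate of 18 | CCCCB(CCCC)O[C@H](c1ccc(OCc2ccccc2)c(OCc2ccccc2)c1)[C@H](OCc1ccccc1)C(=O)N1[C@@H](Cc2ccccc2)COC1=O | intermediate (not isolated)
18 | (S)-4-benzyl-3-[(2S,3R)-2-(benzyloxy)-3-[3,4-bis(benzyloxy)phenyl]-3-hydroxypropanoyl]oxazolidin-2-one | O[C@H](c1ccc(OCc2ccccc2)c(OCc2ccccc2)c1)[C@H](OCc1ccccc1)C(=O)N1[C@@H](Cc2ccccc2)COC1=O | intermediate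
19 | (1R,2R)-2-(benzyloxy)-1-[3,4-bis(benzyloxy)phenyl]propane-1,3-diol | O[C@H](c1ccc(OCc2ccccc2)c(OCc2ccccc2)c1)[C@H](OCc1ccccc1)CO | intermediate
20 | (2S,3R)-2-(benzyloxy)-3-[3,4-bis(benzyloxy)phenyl]-3-hydroxypropanal | O[C@H](c1ccc(OCc2ccccc2)c(OCc2ccccc2)c1)[C@H](OCc1ccccc1)C=O | intermediate
21 | 3,5-bis(benzyloxy)-6-(penta-O-benzylepicatechin-4β-yl)-1,2-didehydrobenzene (aryne; triple bond between the future C8a and C4a of unit 2) | c1(OCc2ccccc2)cc(OCc2ccccc2)c2c(c1)O[C@H](c1ccc(OCc3ccccc3)c(OCc3ccccc3)c1)[C@H](OCc1ccccc1)[C@H]2C1=C(OCc3ccccc3)C=C(OCc3ccccc3)C#C1 | intermediate (not isolated)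
22 | penta-O-benzylepicatechin-(4β→8)-3,5,7,3',4'-penta-O-benzyl-4-hydroxyepicatechin (2R,3R in both units; C4 carbinol of unit 2 as a mixture of epimers) | c1(OCc2ccccc2)cc(OCc2ccccc2)c2c(c1)O[C@H](c1ccc(OCc3ccccc3)c(OCc3ccccc3)c1)[C@H](OCc1ccccc1)[C@H]2c1c(OCc3ccccc3)cc(OCc3ccccc3)c2c1O[C@H](c1ccc(OCc3ccccc3)c(OCc3ccccc3)c1)[C@H](OCc1ccccc1)C2O | intermediate
23 | eicosa-O-benzyl epicatechin-(4β→8) tetramer (four penta-O-benzylepicatechin units joined 4β→8) | c1(OCc2ccccc2)cc(OCc2ccccc2)c2c(c1)O[C@H](c1ccc(OCc3ccccc3)c(OCc3ccccc3)c1)[C@H](OCc1ccccc1)[C@H]2c1c(OCc3ccccc3)cc(OCc3ccccc3)c2c1O[C@H](c1ccc(OCc3ccccc3)c(OCc3ccccc3)c1)[C@H](OCc1ccccc1)[C@H]2c1c(OCc3ccccc3)cc(OCc3ccccc3)c2c1O[C@H](c1ccc(OCc3ccccc3)c(OCc3ccccc3)c1)[C@H](OCc1ccccc1)[C@H]2c1c(OCc3ccccc3)cc(OCc3ccccc3)c2c1O[C@H](c1ccc(OCc3ccccc3)c(OCc3ccccc3)c1)[C@H](OCc1ccccc1)C2 | intermediate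
24 | epicatechin-(4β→8)-epicatechin-(4β→8)-epicatechin-(4β→8)-epicatechin (the all-4β→8 epicatechin tetramer) | Oc1cc(O)c2c(c1)O[C@H](c1ccc(O)c(O)c1)[C@H](O)[C@H]2c1c(O)cc(O)c2c1O[C@H](c1ccc(O)c(O)c1)[C@H](O)[C@H]2c1c(O)cc(O)c2c1O[C@H](c1ccc(O)c(O)c1)[C@H](O)[C@H]2c1c(O)cc(O)c2c1O[C@H](c1ccc(O)c(O)c1)[C@H](O)C2 | target

**Step count.** Total: 14 steps. Longest linear sequence: 8 steps (steps 1, 2, 3, 6, 7, 12, 13, 14).

**Steps most likely to fail**

1. Step 12 (Proposed new method). The C4a anion may be protonated before it reaches the aldehyde, which would leave only an aryl ether. The hindered alcohol may add at the wrong aryne carbon under steric pressure from the unit 1 group at C8. The aryne may be captured internally by the 3-benzyloxy oxygen of unit 1. The aldehyde 20 may undergo retro-aldol cleavage or epimerisation under fluoride. Fallback (known chemistry, giving up the ring construction on the aryne): the fallback sets out from 5. DDQ and 2-ethoxyethanol in CH2Cl2 should oxidise the only C4 methylene of 5 (lower unit) by benzylic hydride abstraction to give 4β-(2-ethoxyethoxy)-deca-O-benzyl epicatechin-(4β→8)-epicatechin F1. F1 is a C4-activated dimer that should react with excess 5 under TMSOTf in CH2Cl2 at −78 °C by 4β-selective Friedel–Crafts coupling. The fallback comes back to the route at 23.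

2. Step 6. The flavanyl cation may alkylate 7 at the carbon between the two benzyloxy groups or at oxygen instead of ortho to the hydroxyl, or the electrophile 4 may self-condense. Fallback (blocking the competing carbon): the fallback sets out from 7. One further equivalent of NBS in MeCN at 0 °C should brominate para to the free hydroxyl and give 2,4-dibromo-3,5-bis(benzyloxy)phenol F2, which has only one free ring carbon, ortho to the hydroxyl. Alkylation of F2 with 4 (TMSOTf, CH2Cl2, −78 °C) can then give only 2,4-dibromo-3,5-bis(benzyloxy)-6-(penta-O-benzylepicatechin-4β-yl)phenol F3. O-silylation of F3 (HMDS), double bromine–lithium exchange (n-BuLi, 2.2 equiv, THF, −78 °C), retro-Brook shift at the ortho position and aqueous NH4Cl quench should give 3,5-bis(benzyloxy)-2-(penta-O-benzylepicatechin-4β-yl)-6-(trimethylsilyl)phenol F4, with the blocking bromine replaced by hydrogen. Triflation of F4 (Tf2O, pyridine, CH2Cl2, 0 °C) comes back to the route at 11.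

3. Step 13. The dimer cation may self-condense through the free C8 of unit 1, attack C6 instead of C8 of unit 3, or the acid may scramble interflavan bonds already present. Fallback (thioether activation by a thiophilic silver salt instead of acid ionisation of the carbinol): the fallback sets out from 22. Phenylmethanethiol with BF3·OEt2 in CH2Cl2 at −78 °C should give the shelf-stable penta-O-benzylepicatechin-(4β→8)-4β-(benzylthio)-3,5,7,3',4'-penta-O-benzylepicatechin F5. F5 should couple with 5 under AgBF4 in THF at 0 °C in an essentially acid-free medium. The fallback comes back to the route at 23.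

**Further compounds**

F1 | step 12 | 4β-(2-ethoxyethoxy)-deca-O-benzyl epicatechin-(4β→8)-epicatechin (alkoxy group at C4 of the lower unit) | c1(OCc2ccccc2)cc(OCc2ccccc2)c2c(c1)O[C@H](c1ccc(OCc3ccccc3)c(OCc3ccccc3)c1)[C@H](OCc1ccccc1)[C@H]2c1c(OCc3ccccc3)cc(OCc3ccccc3)c2c1O[C@H](c1ccc(OCc3ccccc3)c(OCc3ccccc3)c1)[C@H](OCc1ccccc1)[C@H]2OCCOCC
F2 | step 6 | 2,4-dibromo-3,5-bis(benzyloxy)phenol | Oc1c(Br)c(OCc2ccccc2)c(Br)c(OCc2ccccc2)c1
F3 | step 6 | 2,4-dibromo-3,5-bis(benzyloxy)-6-(penta-O-benzylepicatechin-4β-yl)phenol | c1(OCc2ccccc2)cc(OCc2ccccc2)c2c(c1)O[C@H](c1ccc(OCc3ccccc3)c(OCc3ccccc3)c1)[C@H](OCc1ccccc1)[C@H]2c1c(OCc3ccccc3)c(Br)c(OCc3ccccc3)c(Br)c1O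
F4 | step 6 | 3,5-bis(benzyloxy)-2-(penta-O-benzylepicatechin-4β-yl)-6-(trimethylsilyl)phenol | c1(OCc2ccccc2)cc(OCc2ccccc2)c2c(c1)O[C@H](c1ccc(OCc3ccccc3)c(OCc3ccccc3)c1)[C@H](OCc1ccccc1)[C@H]2c1c(OCc3ccccc3)cc(OCc3ccccc3)c([Si](C)(C)C)c1O
F5 | step 13 | penta-O-benzylepicatechin-(4β→8)-4β-(benzylthio)-3,5,7,3',4'-penta-O-benzylepicatechin | c1(OCc2ccccc2)cc(OCc2ccccc2)c2c(c1)O[C@H](c1ccc(OCc3ccccc3)c(OCc3ccccc3)c1)[C@H](OCc1ccccc1)[C@H]2c1c(OCc3ccccc3)cc(OCc3ccccc3)c2c1O[C@H](c1ccc(OCc3ccccc3)c(OCc3ccccc3)c1)[C@H](OCc1ccccc1)[C@H]2SCc1ccccc1
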